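**Analysis of the target**

Target 19 is a (2S)-flavanone: a chroman-4-one in which benzene ring A is fused to the oxygen heterocycle (ring C: O1, C2, C3, C4, C4a, C8a), and C2 carries ring B, a 3-hydroxy-4-methoxyphenyl group. Ring A is substituted everywhere except C6, with methoxy groups at C5 and C7 and a prenyl (3-methylbut-2-enyl) group at C8, next to the ring oxygen. C2 is the only stereocentre, so the task is absolute control, not relative control. That centre is fragile. It lies β to the C4 carbonyl, so base or hot acid opens ring C by retro-oxa-Michael cleavage to an achiral 2'-hydroxy enone that recloses without selectivity, and the 4'-methoxy group makes the benzylic C2–O1 bond easy to ionise in acid. The trisubstituted prenyl alkene excludes hydrogenolysis, strong electrophiles and strong protic acid, and the single free phenol on ring B must be distinguished from three methyl ethers. The two real difficulties are to create C2 under kinetic control without passing through the ring-opened enone, and to put prenyl on C8 and not on C6. The plan rests on one feature: C2 is a benzylic carbon bound to O1, and if C3 and C4 are written as a vinyl group it is the substituted end of a 3-arylallyl electrophile, which a chiral iridium catalyst can join to the ring A phenol oxygen with control of configuration. The phenol this requires, 4, has only one free ortho carbon, which becomes C4a and so fixes prenyl at C8.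

**Retrosynthetic reasoning**

19 ⇒ 18. The methoxymethyl acetal on the ring B oxygen is removed last. A free phenol on ring B would compete as a nucleophile in the etherification and would be acylated during ring closure. Among the usual phenol protecting groups the acetal is the one that survives hydride, borane, base and the iridium step and is removed without base or hydrogen. It is cleaved at the flavanone stage because O1 is then conjugated to the C4 carbonyl and C2–O1 is at its least ionisable.

18 ⇒ 16 (through 17). The C4–C4a bond is cut. This leaves ring C open but C2 already in place, and the forward reaction is an intramolecular Friedel–Crafts acylation. The acyl chain can reach only the ortho carbon of the ether oxygen, and ring A has exactly one free ortho carbon, so regiochemistry is fixed by the substitution pattern. That carbon is activated by three oxygen substituents, which is what permits mild, buffered conditions. Cutting O1–C2 at this stage instead would lead back to the ring-opened enone, whose closure is reversible and unselective.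

16 ⇒ 14 ⇒ 12 (through 15 and 13). The carboxylic acid is traced to a terminal vinyl group by functional-group changes only: oxidation of a primary alcohol, which in turn comes from anti-Markovnikov hydration of the alkene. The vinyl group carries exactly C3 and C4. The forward steps must distinguish the monosubstituted alkene from the trisubstituted prenyl alkene and must not ionise or eliminate the benzylic ether.

12 ⇒ 4 (as its lithium salt 11) + 10. The O1–C2 bond is cut. This is the strategic disconnection: it divides the molecule into the ring A phenol and a linear, achiral ring B allyl carbonate of similar size, and the forward reaction creates the only stereocentre as it forms the bond. The forward reaction has to give the branched ether, attack through oxygen, and one enantiomer; all three are under control of the iridium catalyst and its chiral ligand, not of the substrate.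

10 ⇒ 9 ⇒ 8 ⇒ 6 + 7, and 6 ⇒ 5. The carbonate comes from allylic alcohol 9, the alcohol from ester 8 by 1,2-reduction, and the ester from aldehyde 6 and phosphonate 7 by a Horner–Wadsworth–Emmons olefination that sets the (E) geometry the iridium step requires. Aldehyde 6 is protected isovanillin 5, which already has the ring B oxygen pattern.

4 ⇒ 1 + 2 (through 3). The aryl–prenyl bond is cut. Phenol 1 is symmetric, so its two ortho carbons are equivalent and ortho C-alkylation of its sodium salt 3 with 2 can give only one mono-prenyl ortho product.

**Alternatives that were turned down**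

Alternative 1: Cut O1–C8a and close ring C last by intramolecular aryl C–O coupling. The open-chain diol triflate A2 would be treated with Pd2(dba)3, a bulky biarylphosphine and Cs2CO3. Zerovalent palladium inserts into the aryl–triflate bond at C8a and the C2 alkoxide is transferred to that carbon, giving flavan-4-ol A1.
- For: C2 would be made as an ordinary secondary carbinol by dependable asymmetric reduction or aldol chemistry, and the coupling forms the bond at the aromatic carbon, so the configuration cannot be lost in the key step. There is also no acid-sensitive acylation. On both points it is stronger than the chosen route.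
- Against: the triflate carbon is flanked by the prenyl group and the side chain on an electron-rich ring, so oxidative addition is slow. The palladium alkoxide of a secondary benzylic alcohol has a β-hydrogen, and β-hydride elimination competes with C–O reductive elimination. Carbonate can cleave the triflate at sulfur.
- Step economy: A2 needs a pentasubstituted ring A and a second stereocentre at C4 that is controlled only to be oxidised away, followed by oxidation and deprotection.
- Comparison: the chosen route attaches O1 from a simple trisubstituted phenol in one catalytic step and builds no sacrificial stereocentre.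

Alternative 2: Remove the C4 carbonyl retrosynthetically and introduce it last by benzylic oxidation. Flavan A4, with bromine holding C8 and an acetate on ring B, would be treated with DDQ in wet solvent. Hydride abstraction from C4, capture of the cation by water and a second oxidation give ketone A3.
- For: a flavan has no carbonyl and therefore no retro-oxa-Michael pathway, so C2 is robust through many steps. This is better than the chosen route, whose intermediates 12 to 16 are acid-sensitive benzylic ethers.
- Against: C2–H is also benzylic, α to oxygen and attached to a para-methoxyaryl ring, so hydride abstraction there would destroy the stereocentre. DDQ also dehydrogenates C2–C3 of flavanones. The prenyl group cannot be present during the oxidation because of its allylic C–H bonds.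
- Step economy: prenyl must be installed afterwards by cross-coupling at a bromide flanked by two oxygen substituents, with the usual α/γ ambiguity, and the acetate must then be removed from a base-sensitive flavanone.
- Comparison: the chosen route carries prenyl from the first step and needs no oxidant that can attack C2–H.

Alternative 3: Cut C8–C1'' and trace the prenyl group to an ether on O5. The 5-O-prenyl flavanone A6 would be heated with Eu(fod)3, so that a Claisen shift to C6 followed by a Cope shift to C8 gives the 8-prenyl-5-hydroxyflavanone A5.
- For: the prenyl group is delivered intramolecularly to a finished flavanone with a normal prenyl terminus, and a natural (2S)-flavanone with the same ring B could supply C2. For placing prenyl this is arguably cleaner than step 1 of the chosen route, which relies on phenoxide C-alkylation of modest selectivity.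
- Against: the key step does not create C2. The centre must be bought or made separately and then survive heating with a Lewis acid and a final methylation of the chelated 5-hydroxyl, which needs base and heat, the conditions that open ring C. Enolisation at the halfway stage would leave a reverse-prenyl unit on C6.
- Comparison: the chosen route makes C2 by catalyst control, does not depend on the enantiomeric purity of a natural flavanone, and never exposes the finished flavanone to base.

Key step: step 6

Assumption: the (Sa,Sc,Sc) enantiomer of the phosphoramidite is taken to be the one that leads to the (S) ether, following the usual sense of induction of this catalyst family with aryl-substituted allyl carbonates and heteroatom nucleophiles. If the sense proves to be the reverse, the antipodal ligand is used with no other change.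

**Route**

Step 1
Reactants: 1 3,5-dimethoxyphenol; 2 prenyl bromide (1-bromo-3-methylbut-2-ene)
Product: 4 3,5-dimethoxy-2-(3-methylbut-2-en-1-yl)phenol, via sodium phenoxide 3 (not isolated)
Conditions: NaH (1.0 equiv), toluene, 0 °C → rt; then 2 (0.9 equiv), rt
Reagents that add atoms: sodium hydride, [NaH] (sodium of 3 only)
Why: Ortho C-alkylation of a sodium phenoxide in a non-polar solvent: the tight ion pair in toluene delivers the allylic bromide to the ortho carbon through a cyclic transition state, which suppresses O-alkylation and para attack; the two ortho carbons of 1 are equivalent, and SN2 attack at the primary carbon of 2 keeps the normal prenyl unit.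

Step 2
Reactants: 5 isovanillin (3-hydroxy-4-methoxybenzaldehyde)
Product: 6 4-methoxy-3-(methoxymethoxy)benzaldehyde
Conditions: MOMCl, i-Pr2NEt, CH2Cl2, 0 °C → rt
Reagents that add atoms: chloromethyl methyl ether, COCCl
Why: O-alkylation of the phenol to its methoxymethyl acetal; this masks the only other phenoxide that could compete in step 6, and the acetal is stable to the base, hydride and borane used later.

Step 3
Reactants: 6 4-methoxy-3-(methoxymethoxy)benzaldehyde; 7 triethyl phosphonoacetate
Product: 8 ethyl (E)-3-[4-methoxy-3-(methoxymethoxy)phenyl]prop-2-enoate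
Conditions: NaH, THF, 0 °C → rt
Reagents that add atoms: none
Why: Horner–Wadsworth–Emmons olefination; a stabilised phosphonate anion and an aromatic aldehyde should give the (E)-cinnamate almost exclusively, and the two new carbons are the future C3 and C4.

Step 4
Reactants: 8 ethyl (E)-3-[4-methoxy-3-(methoxymethoxy)phenyl]prop-2-enoate
Product: 9 (E)-3-[4-methoxy-3-(methoxymethoxy)phenyl]prop-2-en-1-ol
Conditions: i-Bu2AlH (2.5 equiv), CH2Cl2, −78 → 0 °C; aq. potassium sodium tartrate work-up
Reagents that add atoms: none
Why: 1,2-Reduction of an α,β-unsaturated ester by i-Bu2AlH at low temperature gives the allylic alcohol without touching the alkene geometry or the acetal.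

Step 5
Reactants: 9 (E)-3-[4-methoxy-3-(methoxymethoxy)phenyl]prop-2-en-1-ol
Product: 10 (E)-3-[4-methoxy-3-(methoxymethoxy)phenyl]prop-2-en-1-yl methyl carbonate
Conditions: ClCO2Me, pyridine, CH2Cl2, 0 °C
Reagents that add atoms: methyl chloroformate, COC(=O)Cl
Why: Acylation of a primary allylic alcohol with a chloroformate; the methyl carbonate is the leaving group that the iridium catalyst ionises readily, and it leaves as CO2 and methoxide.

Step 6
Reactants: 4 3,5-dimethoxy-2-(3-methylbut-2-en-1-yl)phenol; 10 (E)-3-[4-methoxy-3-(methoxymethoxy)phenyl]prop-2-en-1-yl methyl carbonate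
Product: 12 (S)-1,5-dimethoxy-3-({1-[4-methoxy-3-(methoxymethoxy)phenyl]prop-2-en-1-yl}oxy)-2-(3-methylbut-2-en-1-yl)benzene, via lithium phenoxide 11 (not isolated)
Conditions: 4, n-BuLi, THF, 0 °C (gives 11, 1.5 equiv); [Ir(cod)Cl]2 (2 mol %), (Sa,Sc,Sc)-O,O'-(1,1'-binaphthyl-2,2'-diyl) N,N-bis(1-phenylethyl)phosphoramidite (4 mol %), pre-activated with n-PrNH2 (THF, 50 °C, then evaporated); 10 (1.0 equiv), THF, rt
Reagents that add atoms: n-butyllithium, [Li]CCCC (lithium of 11 only)
Why: Iridium-catalysed asymmetric allylic etherification of an aryl-substituted allyl carbonate with an alkali phenoxide, a known reaction type. The cyclometalated monovalent iridium complex formed from [Ir(cod)Cl]2 and the phosphoramidite ionises carbonate 10 with inversion to an η3-allyl complex of trivalent iridium, and the methyl carbonate anion falls apart to CO2 and methoxide. Phenoxide 11 attacks from outside the metal, anti to iridium, at the aryl-bearing terminus, which is the more positively polarised carbon and leads directly to the iridium complex of the terminal alkene; this forms the O1–C2 bond and gives the branched ether. No ring is closed in this step. The new stereocentre C2 is set by the catalyst alone: the ligand determines which face of the allyl unit binds to iridium and the nucleophile takes the opposite face, so the (Sa,Sc,Sc) ligand is expected to give (S) and its antipode (R). The step needs branched over linear selectivity, O- over C-allylation of an electron-rich ambident phenoxide, and chemoselectivity over the prenyl group. The lithium counter-ion in THF should keep attack on oxygen, the electron-rich phenoxide is a poor leaving group so 12 should not re-ionise, and the trisubstituted prenyl alkene neither binds the catalyst nor carries a leaving group. One ortho substituent on the phenoxide lies within the known scope, and excess 4 is recoverable.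

Step 7
Reactants: 12 (S)-1,5-dimethoxy-3-({1-[4-methoxy-3-(methoxymethoxy)phenyl]prop-2-en-1-yl}oxy)-2-(3-methylbut-2-en-1-yl)benzene
Product: 14 (3S)-3-[3,5-dimethoxy-2-(3-methylbut-2-en-1-yl)phenoxy]-3-[4-methoxy-3-(methoxymethoxy)phenyl]propan-1-ol, via alkylborane 13 (not isolated)
Conditions: 9-BBN (1.5 equiv), THF, 0 °C → rt; then 3 M NaOH, 30% H2O2, 0 °C → rt
Reagents that add atoms: 9-borabicyclo[3.3.1]nonane, B1C2CCCC1CCC2 (boron and ring carbons of 13 only); hydrogen peroxide, OO (hydroxyl oxygen of 14)
Why: Hydroboration–oxidation; 9-BBN places boron on the terminal carbon of the monosubstituted alkene and reacts far more slowly with the trisubstituted prenyl alkene; boron ends γ to the ether oxygen, so no β-elimination is possible, and C2 is not touched.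

Step 8
Reactants: 14 (3S)-3-[3,5-dimethoxy-2-(3-methylbut-2-en-1-yl)phenoxy]-3-[4-methoxy-3-(methoxymethoxy)phenyl]propan-1-ol
Product: 16 (3S)-3-[3,5-dimethoxy-2-(3-methylbut-2-en-1-yl)phenoxy]-3-[4-methoxy-3-(methoxymethoxy)phenyl]propanoic acid, via aldehyde 15 (not isolated)
Conditions: TEMPO (0.2 equiv), PhI(OAc)2 (2.2 equiv), MeCN–H2O (1:1), rt
Reagents that add atoms: water, O
Why: Oxoammonium-catalysed oxidation of a primary alcohol in aqueous acetonitrile; the aldehyde is hydrated and oxidised on to the acid in the same flask, and the weakly acidic medium avoids base-induced β-elimination of the aryloxide and leaves the prenyl alkene alone.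

Step 9
Reactants: 16 (3S)-3-[3,5-dimethoxy-2-(3-methylbut-2-en-1-yl)phenoxy]-3-[4-methoxy-3-(methoxymethoxy)phenyl]propanoic acid
Product: 18 (2S)-5,7-dimethoxy-2-[4-methoxy-3-(methoxymethoxy)phenyl]-8-(3-methylbut-2-en-1-yl)chroman-4-one, via mixed anhydride 17 (not isolated)
Conditions: (CF3CO)2O (1.5 equiv), 2,6-di-tert-butyl-4-methylpyridine (3 equiv), CH2Cl2 (0.02 M), −20 °C → rt; pH 7 buffer quench
Reagents that add atoms: trifluoroacetic anhydride, O=C(OC(=O)C(F)(F)F)C(F)(F)F (trifluoroacetyl group of 17 only)
Why: Intramolecular Friedel–Crafts acylation through the acyl trifluoroacetate, closing a six-membered ring at the only free ortho carbon of ring A, which is activated by three oxygen substituents and far more nucleophilic than ring B (whose closure would give a five-membered indanone); the hindered pyridine takes up the trifluoroacetic acid so that the para-methoxybenzylic C2–O1 bond, the acetal and the prenyl alkene are not exposed to strong acid, and C2 takes no part in the bond formation.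

Step 10
Reactants: 18 (2S)-5,7-dimethoxy-2-[4-methoxy-3-(methoxymethoxy)phenyl]-8-(3-methylbut-2-en-1-yl)chroman-4-one
Product: 19 (2S)-2-(3-hydroxy-4-methoxyphenyl)-5,7-dimethoxy-8-(3-methylbut-2-en-1-yl)chroman-4-one
Conditions: HCl (1 M in MeOH), MeOH–THF, rt → 40 °C
Reagents that add atoms: none
Why: Acid-catalysed transacetalisation of the aryl methoxymethyl ether to methanol; no base is present, so the retro-oxa-Michael pathway is closed; O1 is now a vinylogous ester oxygen, so C2–O1 is less prone to ionisation than in 12 to 16; the prenyl alkene has no neighbouring free hydroxyl to cyclise onto.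

**Compound list**

1 | 3,5-dimethoxyphenol | COc1cc(O)cc(OC)c1 | starting material
2 | prenyl bromide (1-bromo-3-methylbut-2-ene) | CC(C)=CCBr | starting material
3 | sodium 3,5-dimethoxyphenoxide | COc1cc([O-])cc(OC)c1.[Na+] | intermediate
4 | 3,5-dimethoxy-2-(3-methylbut-2-en-1-yl)phenol | COc1cc(O)c(CC=C(C)C)c(OC)c1 | intermediate
5 | isovanillin (3-hydroxy-4-methoxybenzaldehyde) | COc1ccc(C=O)cc1O | starting material
6 | 4-methoxy-3-(methoxymethoxy)benzaldehyde | COCOc1cc(C=O)ccc1OC | intermediate
7 | triethyl phosphonoacetate | CCOC(=O)CP(=O)(OCC)OCC | starting material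
8 | ethyl (E)-3-[4-methoxy-3-(methoxymethoxy)phenyl]prop-2-enoate | CCOC(=O)/C=C/c1ccc(OC)c(OCOC)c1 | intermediate
9 | (E)-3-[4-methoxy-3-(methoxymethoxy)phenyl]prop-2-en-1-ol | OC/C=C/c1ccc(OC)c(OCOC)c1 | intermediate
10 | (E)-3-[4-methoxy-3-(methoxymethoxy)phenyl]prop-2-en-1-yl methyl carbonate | COC(=O)OC/C=C/c1ccc(OC)c(OCOC)c1 | intermediate
11 | lithium 3,5-dimethoxy-2-(3-methylbut-2-en-1-yl)phenoxide | COc1cc([O-])c(CC=C(C)C)c(OC)c1.[Li+] | intermediate
12 | (S)-1,5-dimethoxy-3-({1-[4-methoxy-3-(methoxymethoxy)phenyl]prop-2-en-1-yl}oxy)-2-(3-methylbut-2-en-1-yl)benzene | COc1ccc([C@H](C=C)Oc2cc(OC)cc(OC)c2CC=C(C)C)cc1OCOC | intermediate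
13 | 9-{(3S)-3-[3,5-dimethoxy-2-(3-methylbut-2-en-1-yl)phenoxy]-3-[4-methoxy-3-(methoxymethoxy)phenyl]propyl}-9-borabicyclo[3.3.1]nonane | COc1ccc([C@H](CCB2C3CCCC2CCC3)Oc2cc(OC)cc(OC)c2CC=C(C)C)cc1OCOC | intermediate
14 | (3S)-3-[3,5-dimethoxy-2-(3-methylbut-2-en-1-yl)phenoxy]-3-[4-methoxy-3-(methoxymethoxy)phenyl]propan-1-ol | COc1ccc([C@H](CCO)Oc2cc(OC)cc(OC)c2CC=C(C)C)cc1OCOC | intermediate
15 | (3S)-3-[3,5-dimethoxy-2-(3-methylbut-2-en-1-yl)phenoxy]-3-[4-methoxy-3-(methoxymethoxy)phenyl]propanal | COc1ccc([C@H](CC=O)Oc2cc(OC)cc(OC)c2CC=C(C)C)cc1OCOC | intermediate
16 | (3S)-3-[3,5-dimethoxy-2-(3-methylbut-2-en-1-yl)phenoxy]-3-[4-methoxy-3-(methoxymethoxy)phenyl]propanoic acid | COc1ccc([C@H](CC(=O)O)Oc2cc(OC)cc(OC)c2CC=C(C)C)cc1OCOC | intermediate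
17 | (3S)-3-[3,5-dimethoxy-2-(3-methylbut-2-en-1-yl)phenoxy]-3-[4-methoxy-3-(methoxymethoxy)phenyl]propanoic trifluoroacetic anhydride | COc1ccc([C@H](CC(=O)OC(=O)C(F)(F)F)Oc2cc(OC)cc(OC)c2CC=C(C)C)cc1OCOC | intermediate
18 | (2S)-5,7-dimethoxy-2-[4-methoxy-3-(methoxymethoxy)phenyl]-8-(3-methylbut-2-en-1-yl)chroman-4-one | COc1ccc([C@@H]2CC(=O)c3c(OC)cc(OC)c(CC=C(C)C)c3O2)cc1OCOC | intermediate
19 | (2S)-2-(3-hydroxy-4-methoxyphenyl)-5,7-dimethoxy-8-(3-methylbut-2-en-1-yl)chroman-4-one | COc1ccc([C@@H]2CC(=O)c3c(OC)cc(OC)c(CC=C(C)C)c3O2)cc1O | target

**Step count and weak points**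

Total: 10 steps. Longest linear sequence: 9 steps (5 → 6 → 8 → 9 → 10 → 12 → 14 → 16 → 18 → 19); the phenol branch adds one step (1 → 4).

Step 6 (key step). The most likely failures are allylation at a ring carbon of the very electron-rich phenoxide instead of at oxygen, and slow erosion of the branched-to-linear ratio and of enantiomeric purity. The erosion would come from re-ionisation of 12 by the catalyst, because the para-methoxyaryl group stabilises the allyl cation. Ether 12 is both benzylic and allylic and may also rearrange on acidic silica, so it should be filtered through base-washed silica and carried straight into step 7.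

The fallback sets out from 9 and 4 and comes back at 14. Asymmetric epoxidation of 9 (Ti(Oi-Pr)4, L-(+)-diisopropyl tartrate, t-BuOOH, 4 Å sieves, CH2Cl2, −20 °C) should give the (2S,3S)-epoxy alcohol F1. Hydride delivery to C2 with NaAlH2(OCH2CH2OMe)2 in DME opens it to the (R)-1,3-diol F2, and TBSCl with imidazole silylates the primary hydroxyl to give the mono-silyl ether F3. A Mitsunobu reaction of F3 with 4 (PPh3, diisopropyl azodicarboxylate, toluene, 0 °C) inverts the carbinol to the (S)-aryl ether F4, and Bu4NF in THF releases 14. This route creates C2 by reagent control and replaces steps 5 to 7. Its own weak points are the acid lability of the electron-rich aryl epoxide and partial SN1 character in the Mitsunobu step.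

Step 9. Ionisation of the para-methoxybenzylic C2–O1 bond under the acylating conditions would racemise C2 or fragment the chain. Loss of the acetal or addition of trifluoroacetic acid to the prenyl alkene is possible if the buffer is insufficient, and closure onto ring B is a minor risk.

The fallback sets out from 16 and comes back at 18. Coupling with Me2NH·HCl (1-ethyl-3-(3-dimethylaminopropyl)carbodiimide hydrochloride, 1-hydroxybenzotriazole, i-Pr2NEt, CH2Cl2) gives the N,N-dimethylamide F5. Triflic anhydride with 2-fluoropyridine in CH2Cl2 (−78 → 0 °C) activates the amide, and ring A attacks the resulting iminium carbon in an intramolecular Vilsmeier–Haack-type arylation to give the cyclic iminium triflate F6. Aqueous NaHCO3 hydrolyses F6 to 18. The medium stays basic throughout, so no protic acid reaches C2–O1.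

Step 1. Competing O-alkylation, attack at the para carbon between the two methoxy groups, and double prenylation would lower the amount of 4 and complicate purification.

The fallback sets out from 1 and comes back at 4. Protection (MOMCl, i-Pr2NEt, CH2Cl2) gives the methoxymethyl ether F7. Directed ortho-lithiation (n-BuLi, THF, 0 °C) between the acetal oxygen and a methoxy group gives the aryllithium F8. Copper-catalysed allylation (CuI, 10 mol %, then 2, −78 °C → rt) gives the prenylated methoxymethyl ether F9, and brief treatment with dilute HCl in MeOH at rt releases 4. Regiochemistry is then set by the directing groups and not by ion pairing, at the cost of two steps.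

Step 10. Protic acid may add methanol or water to the prenyl alkene, or partly epimerise C2 through reversible opening of ring C on prolonged exposure.

The fallback sets out from 18 and comes back at 19. Me3SiOTf with 2,2'-bipyridyl in CH2Cl2 at 0 °C transfers the methoxymethyl unit to the pyridine nitrogen and leaves the aryl trimethylsilyl ether F10. Addition of water at rt hydrolyses F10 to 19. This cleaves the acetal by silyl transfer without any Brønsted acid.

**Further compounds**

F1 | step 6 | (2S,3S)-{3-[4-methoxy-3-(methoxymethoxy)phenyl]oxiran-2-yl}methanol | COCOc1cc([C@H]2[C@@H](O2)CO)ccc1OC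
F2 | step 6 | (R)-1-[4-methoxy-3-(methoxymethoxy)phenyl]propane-1,3-diol | COCOc1cc([C@H](O)CCO)ccc1OC
F3 | step 6 | (R)-3-[tert-butyl(dimethyl)silyloxy]-1-[4-methoxy-3-(methoxymethoxy)phenyl]propan-1-ol | COCOc1cc([C@H](O)CCO[Si](C)(C)C(C)(C)C)ccc1OC
F4 | step 6 | (S)-tert-butyl{3-[3,5-dimethoxy-2-(3-methylbut-2-en-1-yl)phenoxy]-3-[4-methoxy-3-(methoxymethoxy)phenyl]propoxy}dimethylsilane | COc1ccc([C@H](CCO[Si](C)(C)C(C)(C)C)Oc2cc(OC)cc(OC)c2CC=C(C)C)cc1OCOC
F5 | step 9 | (3S)-3-[3,5-dimethoxy-2-(3-methylbut-2-en-1-yl)phenoxy]-3-[4-methoxy-3-(methoxymethoxy)phenyl]-N,N-dimethylpropanamide | COc1ccc([C@H](CC(=O)N(C)C)Oc2cc(OC)cc(OC)c2CC=C(C)C)cc1OCOC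
F6 | step 9 | (2S)-N-{5,7-dimethoxy-2-[4-methoxy-3-(methoxymethoxy)phenyl]-8-(3-methylbut-2-en-1-yl)chroman-4-ylidene}-N-methylmethanaminium trifluoromethanesulfonate | COc1ccc([C@@H]2CC(=[N+](C)C)c3c(OC)cc(OC)c(CC=C(C)C)c3O2)cc1OCOC.[O-]S(=O)(=O)C(F)(F)F
F7 | step 1 | 1,3-dimethoxy-5-(methoxymethoxy)benzene | COCOc1cc(OC)cc(OC)c1
F8 | step 1 | [2,4-dimethoxy-6-(methoxymethoxy)phenyl]lithium | [Li]c1c(OC)cc(OC)cc1OCOC
F9 | step 1 | 1,5-dimethoxy-3-(methoxymethoxy)-2-(3-methylbut-2-en-1-yl)benzene | COCOc1cc(OC)cc(OC)c1CC=C(C)C
F10 | step 10 | (2S)-5,7-dimethoxy-2-[4-methoxy-3-(trimethylsilyloxy)phenyl]-8-(3-methylbut-2-en-1-yl)chroman-4-one | COc1ccc([C@@H]2CC(=O)c3c(OC)cc(OC)c(CC=C(C)C)c3O2)cc1O[Si](C)(C)C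
A1 | alternative 1 | (2S,4R)-5,7-dimethoxy-2-[4-methoxy-3-(methoxymethoxy)phenyl]-8-(3-methylbut-2-en-1-yl)chroman-4-ol | COc1ccc([C@@H]2C[C@@H](O)c3c(OC)cc(OC)c(CC=C(C)C)c3O2)cc1OCOC
A2 | alternative 1 | 2-{(1R,3S)-1,3-dihydroxy-3-[4-methoxy-3-(methoxymethoxy)phenyl]propyl}-3,5-dimethoxy-6-(3-methylbut-2-en-1-yl)phenyl trifluoromethanesulfonate | COc1ccc([C@@H](O)C[C@@H](O)c2c(OC)cc(OC)c(CC=C(C)C)c2OS(=O)(=O)C(F)(F)F)cc1OCOC
A3 | alternative 2 | (2S)-3'-acetoxy-8-bromo-5,7,4'-trimethoxyflavanone | COc1ccc([C@@H]2CC(=O)c3c(OC)cc(OC)c(Br)c3O2)cc1OC(C)=O
A4 | alternative 2 | (2S)-3'-acetoxy-8-bromo-5,7,4'-trimethoxyflavan | COc1ccc([C@@H]2CCc3c(OC)cc(OC)c(Br)c3O2)cc1OC(C)=O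
A5 | alternative 3 | (2S)-5-hydroxy-7,4'-dimethoxy-3'-(methoxymethoxy)-8-(3-methylbut-2-en-1-yl)flavanone | COc1ccc([C@@H]2CC(=O)c3c(O)cc(OC)c(CC=C(C)C)c3O2)cc1OCOC
A6 | alternative 3 | (2S)-7,4'-dimethoxy-3'-(methoxymethoxy)-5-(3-methylbut-2-en-1-yloxy)flavanone | COc1ccc([C@@H]2CC(=O)c3c(OCC=C(C)C)cc(OC)cc3O2)cc1OCOC
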